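(The earlier runs and the new flask are simulated for substances that don't exist, and the scatter is random.)

The easy step first: in the beta run the starting material falls from 91.7% at 10.0 s to 70.7% at 50.0 s, and read as a pseudo-first-order decay this gives 1.78 min as the beta half-life, the time in which the starting material left falls to 0.5 of itself.

the same everywhere: starting material 0.066 M; protic impurity 1.32 mM; spent carrier 0.66 mM
- beta: salt in the second phase 0.26 M; run made earlier
- flask: salt in the second phase 0.132 M; volume of the second phase over the first 0.50

beta run (percent of the starting material charged)

| time / s | product / % | starting material / % |
|---|---|---|
| 10.0 | 6.5 | 91.7 |
| 20.0 | 12.7 | 86.2 |
| 30.0 | 18.0 | 80.1 |
| 50.0 | 26.9 | 70.7 |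

(scatter of a reading: 0.5 percentage points)

- in the second phase: salt in the second phase, spent salt in the second phase; everything else is in the first
- charges count per volume of the first phase; a concentration in a rate is the amount of a species over the volume of its own phase; every rate counts per litre of the first phase
- the numbers in the tables scatter with a standard deviation of 0.5 percentage points
- steps under discussion: spent carrier + salt in the second phase <-> fresh carrier + spent salt in the second phase; starting material + fresh carrier -> product + spent carrier; starting material + fresh carrier -> spent catalyst; starting material + protic impurity -> quenched substrate
- the earlier runs hold the two phases in the same ratio of volumes as the flask asked about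
- no earlier run changes the charge of salt in the second phase; that part of a forecast is a guess

1. apparent order in salt in the second phase when 50% of the starting material are converted (percent change of the rate of making product for one percent more salt in the second phase charged)

The flask on the bench has the beta charges of starting material, protic impurity and spent carrier, but its salt charge is lower by a factor of 1.97, and I leave its volume ratio at 0.50, the ratio of the beta run, so that the salt charge is what differs. Early on, the protic impurity should take about 2.00% of the starting material, as the gap of 1.80% in the first beta reading suggests, so a small shortfall in the balance is no alarm. If the rate goes with the salt to a power that stays the same along the run, and the other charges and the volume ratio stay as in the beta run, the flask's half-life is the beta half-life times the salt factor to that power, so for a power between 0 and 1 I expect between 1.78 min and 3.51 min. The forecast says 0.35, with a range of 0.08 to 0.75, on the ground that “The data cannot separate these”; by my rule its value means 2.26 min.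

The simulation gives 0.72, above the forecast's value and inside its range.

    spent carrier + salt in the second phase ⇌ fresh carrier + spent salt in the second phase (K = 0.380, k = 6.40 M⁻¹ s⁻¹)
    starting material + fresh carrier → product + spent carrier (k = 15.0 M⁻¹ s⁻¹)
    starting material + fresh carrier → spent catalyst (k = 0.0920 M⁻¹ s⁻¹)
    starting material + protic impurity → quenched substrate (k = 2.20 M⁻¹ s⁻¹)

At 1.15 min the flask's half-life of starting material by the product step is 2.7 min, longer by a factor of 1.54 than the beta half-life of 1.78 min, which is a reading taken between 10.0 s and 50.0 s of the beta run, and shorter than the 3.51 min that my rule gives for a power of 1. Taken across these two different moments and through the salt factor of 1.97, that stretch is a power of 0.635, while the order in the flask at 50% conversion is 0.72.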